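**Target:** (2S,6S)-6-decyl-2-heptyl-2,3,5,6-tetrahydro-4H,8H-pyrano[3,4-b]pyran-4,8-dione. Locants: O1, C2 (heptyl), C3, C4 (ketone), C4a, C5, C6 (decyl), O7, C8 (lactone C=O), C8a. Ring A is the lactone, ring B the dihydropyranone.

**Plan**
- Cuts: ring B at C2–C3 and O1–C8a (aldol with octanal, then addition–elimination at a C8a methoxy group); ring A at C5–C6 and O7–C8 (hetero-Diels–Alder with undecanal); the C4a=C8a olefin by Horner–Wadsworth–Emmons back to biacetyl and an α-methoxy phosphonoacetate.
- Forward order: C4a=C8a first, then ring A, then ring B; the core comes from one enone ester, the two side chains from two aldehydes.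
- Enabling feature: C5 is the γ-carbon of the C8 carbonyl through the C4a=C8a double bond, so C8=C8a–C4a=C5 (as its silyl ketene acetal) is a 1-oxy-diene and C6–O7 is an aldehyde carbonyl; ring A is their [4+2] adduct.
- The competing acidic C3 methyl of the C4 ketone is silenced as a silyl enol ether during dienolisation.
- Stereochemistry: C6 and C2 are too far apart to relay, so each is set by the catalyst: Re-face attack on undecanal (step 4) and on octanal (step 6) with (R)-BINOL/Ti(OiPr)4.

Key step: step 4

Remark: 4 and 5 are E/Z mixtures about the future C4a=C8a bond; this geometry is erased in step 3 and fixed by ring A in step 4.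
Remark: (S) at C6 and at C2 both correspond to Re-face attack on the aldehyde; the (R)-antipode of BINOL is assigned from the usual facial model for BINOL–Ti(OiPr)4 additions to unbranched aliphatic aldehydes and is the assumption made here.

**Step 1**
Reactants: 1 methyl 2-(dimethoxyphosphoryl)-2-methoxyacetate; 2 butane-2,3-dione
Product: 4 methyl (2E/Z)-2-methoxy-3-methyl-4-oxopent-2-enoate, via lithiated phosphonate 3 (not isolated)
Conditions: LiN(SiMe3)2 (1.05 equiv), THF, −78 °C; then 2 (3 equiv), −78 °C → rt
Reagents that add atoms: none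
Why: Horner–Wadsworth–Emmons olefination of one carbonyl of the activated 1,2-diketone should give the tetrasubstituted alkene with the methoxy group on the ester-bearing carbon, excess biacetyl suppressing a second olefination.

**Step 2**
Reactants: 4 methyl (2E/Z)-2-methoxy-3-methyl-4-oxopent-2-enoate
Product: 5 methyl (2E/Z)-4-(tert-butyldimethylsilyloxy)-2-methoxy-3-methylpenta-2,4-dienoate
Conditions: TBSOTf (1.2 equiv), Et3N (1.5 equiv), CH2Cl2, 0 °C
Reagents that add atoms: tert-butyldimethylsilyl trifluoromethanesulfonate, CC(C)(C)[Si](C)(C)OS(=O)(=O)C(F)(F)F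
Why: Soft enolisation of the methyl ketone, whose only α-hydrogens are on the acetyl methyl, should give the 2-silyloxy diene and so mask the ketone against the strong base of step 3.

**Step 3**
Reactants: 5 methyl (2E/Z)-4-(tert-butyldimethylsilyloxy)-2-methoxy-3-methylpenta-2,4-dienoate
Product: 7 4-(tert-butyldimethylsilyloxy)-1,2-dimethoxy-3-methylidene-1-(trimethylsilyloxy)penta-1,4-diene, via lithium dienolate 6 (not isolated)
Conditions: LiN(iPr)2 (1.1 equiv), THF, −78 °C; then Me3SiCl (1.3 equiv), −78 → 0 °C; pentane, filtration; used crude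
Reagents that add atoms: chlorotrimethylsilane, C[Si](C)(C)Cl
Why: Kinetic γ-deprotonation of the α-methoxy enoate at its 3-methyl group, the only acidic C–H left, followed by O-silylation is the standard preparation of 1-alkoxy-1-silyloxy dienes from β-methyl enoates.

**Step 4**
Reactants: 7 4-(tert-butyldimethylsilyloxy)-1,2-dimethoxy-3-methylidene-1-(trimethylsilyloxy)penta-1,4-diene; 8 undecanal
Product: 11 (6S)-4-acetyl-6-decyl-3-methoxy-5,6-dihydro-2H-pyran-2-one, via ortho ester cycloadduct 9 (not isolated), via silyl enol ether lactone 10 (not isolated)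
Conditions: (R)-BINOL (20 mol %), Ti(OiPr)4 (10 mol %), 4 Å MS, CH2Cl2, −20 °C, 7 (1.3 equiv); then CF3CO2H, wet CH2Cl2, 0 °C
Reagents that add atoms: none
Why: The tetravalent-titanium BINOLate binds undecanal, the unsubstituted CH2 terminus of the silyl ketene acetal diene of 7 (C8=C8a–C4a=C5) attacks the carbonyl carbon and the carbonyl oxygen closes onto C8, in one asynchronous [4+2] event or as a vinylogous Mukaiyama aldol addition followed at once by O–C8 collapse, to give ortho ester 9, which CF3CO2H converts to the lactone and then to the free methyl ketone. The closest known reaction type is the BINOL–titanium catalysed hetero-Diels–Alder reaction of 1-alkoxy-1-silyloxy dienes with aliphatic aldehydes, which gives 6-alkyl-5,6-dihydro-2-pyranones directly. Ring A closes in the [4+2] mode (C5–C6 and O7–C8; in the stepwise limit O7–C8 forms by 6-exo-trig attack on the carboxonium carbon). The only new stereocentre, C6, is set by the catalyst, which is expected to expose the Re face of the aldehyde, corresponding to (S); no resident stereocentre can match or mismatch. The step needs site selectivity between the two nucleophilic termini of 7, secured by the much higher nucleophilicity of the silyl ketene acetal diene over the bulky TBS enol ether and by using the aldehyde as limiting reagent. It also needs γ-regioselectivity, secured because C8a is fully substituted and only γ-attack can end in a six-membered ring.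

**Step 5**
Reactants: 11 (6S)-4-acetyl-6-decyl-3-methoxy-5,6-dihydro-2H-pyran-2-one
Product: 12 (6S)-6-decyl-3-methoxy-4-[1-(trimethylsilyloxy)ethenyl]-5,6-dihydro-2H-pyran-2-one
Conditions: Me3SiOTf (1.2 equiv), Et3N (1.5 equiv), CH2Cl2, 0 °C; used crude
Reagents that add atoms: trimethylsilyl trifluoromethanesulfonate, C[Si](C)(C)OS(=O)(=O)C(F)(F)F
Why: Soft enolisation of the conjugated methyl ketone at its only α-position should give the 1-alkoxy-3-silyloxy diene without a strong base that could open the lactone by γ-deprotonation and β-elimination, so C6 is untouched.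

**Step 6**
Reactants: 12 (6S)-6-decyl-3-methoxy-4-[1-(trimethylsilyloxy)ethenyl]-5,6-dihydro-2H-pyran-2-one; 13 octanal
Product: 16 (2S,6S)-6-decyl-2-heptyl-2,3,5,6-tetrahydro-4H,8H-pyrano[3,4-b]pyran-4,8-dione, via silyl aldol adduct 14 (not isolated), via hydroxy ketone 15 (not isolated)
Conditions: (R)-BINOL (20 mol %), Ti(OiPr)4 (10 mol %), 4 Å MS, Et2O, −20 °C; then CF3CO2H, CH2Cl2, 0 °C
Reagents that add atoms: none
Why: A BINOL–Ti(OiPr)4 catalysed Mukaiyama aldol addition of the silyl enol ether terminus to the Re face of octanal should set C2 as (S) under catalyst control, and acid then closes ring B by 6-endo addition of the C2 hydroxyl to C8a of the vinylogous ester with loss of methanol, the classical dihydropyranone annulation of 1-alkoxy-3-silyloxy dienes.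

**Compound list**
1 | methyl 2-(dimethoxyphosphoryl)-2-methoxyacetate | COC(=O)C(OC)P(=O)(OC)OC | starting material
2 | butane-2,3-dione (biacetyl) | CC(=O)C(C)=O | starting material
3 | lithium salt of 1 (lithiated phosphonate) | [Li+].COC(=O)[C-](OC)P(=O)(OC)OC | intermediate
4 | methyl (2E/Z)-2-methoxy-3-methyl-4-oxopent-2-enoate | COC(=O)C(OC)=C(C)C(C)=O | intermediate
5 | methyl (2E/Z)-4-(tert-butyldimethylsilyloxy)-2-methoxy-3-methylpenta-2,4-dienoate | COC(=O)C(OC)=C(C)C(=C)O[Si](C)(C)C(C)(C)C | intermediate
6 | lithium 4-(tert-butyldimethylsilyloxy)-1,2-dimethoxy-3-methylidenepenta-1,4-dien-1-olate | [Li+].[O-]C(OC)=C(OC)C(=C)C(=C)O[Si](C)(C)C(C)(C)C | intermediate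
7 | 4-(tert-butyldimethylsilyloxy)-1,2-dimethoxy-3-methylidene-1-(trimethylsilyloxy)penta-1,4-diene (ketene acetal E/Z mixture) | C=C(O[Si](C)(C)C(C)(C)C)C(=C)C(OC)=C(OC)O[Si](C)(C)C | intermediate
8 | undecanal | CCCCCCCCCCC=O | starting material
9 | (6S)-4-[1-(tert-butyldimethylsilyloxy)ethenyl]-6-decyl-2,3-dimethoxy-2-(trimethylsilyloxy)-5,6-dihydro-2H-pyran (C2 epimers) | CCCCCCCCCC[C@H]1CC(C(=C)O[Si](C)(C)C(C)(C)C)=C(OC)C(OC)(O[Si](C)(C)C)O1 | intermediate
10 | (6S)-4-[1-(tert-butyldimethylsilyloxy)ethenyl]-6-decyl-3-methoxy-5,6-dihydro-2H-pyran-2-one | CCCCCCCCCC[C@H]1CC(C(=C)O[Si](C)(C)C(C)(C)C)=C(OC)C(=O)O1 | intermediate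
11 | (6S)-4-acetyl-6-decyl-3-methoxy-5,6-dihydro-2H-pyran-2-one | CCCCCCCCCC[C@H]1CC(C(C)=O)=C(OC)C(=O)O1 | intermediate
12 | (6S)-6-decyl-3-methoxy-4-[1-(trimethylsilyloxy)ethenyl]-5,6-dihydro-2H-pyran-2-one | CCCCCCCCCC[C@H]1CC(C(=C)O[Si](C)(C)C)=C(OC)C(=O)O1 | intermediate
13 | octanal | CCCCCCCC=O | starting material
14 | (6S)-6-decyl-3-methoxy-4-[(3S)-3-(trimethylsilyloxy)decanoyl]-5,6-dihydro-2H-pyran-2-one | CCCCCCCCCC[C@H]1CC(C(=O)C[C@H](CCCCCCC)O[Si](C)(C)C)=C(OC)C(=O)O1 | intermediate
15 | (6S)-6-decyl-4-[(3S)-3-hydroxydecanoyl]-3-methoxy-5,6-dihydro-2H-pyran-2-one | CCCCCCCCCC[C@H]1CC(C(=O)C[C@H](CCCCCCC)O)=C(OC)C(=O)O1 | intermediate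
16 | (2S,6S)-6-decyl-2-heptyl-2,3,5,6-tetrahydro-4H,8H-pyrano[3,4-b]pyran-4,8-dione | CCCCCCCCCC[C@H]1CC2=C(O[C@@H](CCCCCCC)CC2=O)C(=O)O1 | target

**Step count**
Total: 6 steps. Longest linear sequence: 6 steps (from 1 and 2); undecanal and octanal enter as single building blocks.

**Steps most likely to fail**

Step 4. The catalyst may discriminate the faces of a linear aldehyde poorly with this more hindered diene. The enol ether terminus may compete for the aldehyde. The ketone may also be unmasked before ring closure, letting a free C6 hydroxyl displace the C8a methoxy group instead of lactonising. The fallback sets out from 7 and comes back at 11, setting C6 by hydrogenation of a flat pyranone instead of by aldehyde face selection. Uncatalysed vinylogous acylation of 7 with undecanoyl chloride (CH2Cl2, −78 → 0 °C) should give the keto ester methyl (2E/Z)-3-[1-(tert-butyldimethylsilyloxy)ethenyl]-2-methoxy-5-oxopentadec-2-enoate F1. DBU in toluene should close the enol lactone 4-[1-(tert-butyldimethylsilyloxy)ethenyl]-6-decyl-3-methoxy-2H-pyran-2-one F2. Wet CF3CO2H should unmask the ketone to 4-acetyl-6-decyl-3-methoxy-2H-pyran-2-one F3. Asymmetric hydrogenation of the C5=C6 bond of this 2-pyranone (H2, Ru(OAc)2(MeO-BIPHEP), HBF4, MeOH, ligand antipode chosen for 6S) should then give 11.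

Step 6. The electron-poor silyl enol ether may add slowly, so that an uncatalysed racemic pathway erodes facial selectivity, and the aldol may dehydrate under acid before ring B closes. The fallback sets out from 11 and comes back at 15, using a stoichiometric chiral boron enolate instead of a catalytic Mukaiyama addition. Enolisation with (−)-Ipc2BCl and Et3N (Et2O, 0 °C) should give the enol borinate (6S)-6-decyl-4-[1-(diisopinocampheylboryloxy)ethenyl]-3-methoxy-5,6-dihydro-2H-pyran-2-one F4. Addition to octanal 13 at −78 °C should give the boron aldolate (6S)-6-decyl-4-[(3S)-3-(diisopinocampheylboryloxy)decanoyl]-3-methoxy-5,6-dihydro-2H-pyran-2-one F5. Oxidative work-up (H2O2, pH 7 buffer) releases 15, and catalytic TsOH in CH2Cl2 closes ring B to 16. The reagent antipode is the one expected to attack the Re face of the aldehyde with methyl-ketone enolates.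

Step 1. The phosphonate anion may enolise biacetyl and start its self-condensation, and collapse to a tetrasubstituted alkene may be slow. The fallback sets out from 2 and comes back at 4, replacing olefination by aldol addition and dehydration. Addition of the lithium enolate of methyl methoxyacetate (LiN(iPr)2, THF, −78 °C) to 2 should give methyl 3-hydroxy-2-methoxy-3-methyl-4-oxopentanoate F6. Dehydration with SOCl2 and pyridine (0 °C) towards the acidic C2 hydrogen should give 4.

**Further compounds**
F1 | step 4 | methyl (2E/Z)-3-[1-(tert-butyldimethylsilyloxy)ethenyl]-2-methoxy-5-oxopentadec-2-enoate | CCCCCCCCCCC(=O)CC(C(=C)O[Si](C)(C)C(C)(C)C)=C(OC)C(=O)OC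
F2 | step 4 | 4-[1-(tert-butyldimethylsilyloxy)ethenyl]-6-decyl-3-methoxy-2H-pyran-2-one | CCCCCCCCCCC1=CC(C(=C)O[Si](C)(C)C(C)(C)C)=C(OC)C(=O)O1
F3 | step 4 | 4-acetyl-6-decyl-3-methoxy-2H-pyran-2-one | CCCCCCCCCCC1=CC(C(C)=O)=C(OC)C(=O)O1
F4 | step 6 | (6S)-6-decyl-4-[1-(diisopinocampheylboryloxy)ethenyl]-3-methoxy-5,6-dihydro-2H-pyran-2-one | CCCCCCCCCC[C@H]1CC(C(=C)OB([C@@H]2C[C@@H]3C[C@H]([C@H]2C)C3(C)C)[C@@H]2C[C@@H]3C[C@H]([C@H]2C)C3(C)C)=C(OC)C(=O)O1
F5 | step 6 | (6S)-6-decyl-4-[(3S)-3-(diisopinocampheylboryloxy)decanoyl]-3-methoxy-5,6-dihydro-2H-pyran-2-one | CCCCCCCCCC[C@H]1CC(C(=O)C[C@H](CCCCCCC)OB([C@@H]2C[C@@H]3C[C@H]([C@H]2C)C3(C)C)[C@@H]2C[C@@H]3C[C@H]([C@H]2C)C3(C)C)=C(OC)C(=O)O1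
F6 | step 1 | methyl 3-hydroxy-2-methoxy-3-methyl-4-oxopentanoate | CC(=O)C(C)(O)C(OC)C(=O)OC
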